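**Retrosynthetic overview** (eudesmane numbering: C4 carbinol, C5/C10 ring fusion, C7 side-chain carbon, C9 ester carbon)
1. Acrylic acid from a 7α-isopropenyl group (SeO2, then Pinnick); ester from the 9β-alcohol and (3R)-3-methylpentanoic acid.
2. C7 by axial cuprate addition to a trans-fused Δ7-9-one; C9 by dissolving-metal reduction to the equatorial alcohol.
3. C4 (α-OH, β-Me) and C5 (α-H) together by syn hydroboration of a tetrasubstituted Δ4 olefin from the face opposite the angular methyl.
4. Key step: Birch reductive methylation of 5-methyl-1-tetralone de-aromatises ring A, creates quaternary C10 and leaves the Δ4 olefin; the racemate is split by an enantiomer-selective enzymatic ketone reduction.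
5. Ring order: ring B is closed first onto the arene (Negishi coupling, Friedel–Crafts acylation); the arene then becomes ring A.

Assumption: (3R)-3-methylpentanoic acid is bought as the single enantiomer.

**Step 1**
Reactants: 1 2-bromotoluene; 2 (4-ethoxy-4-oxobutyl)zinc bromide
Product: 3 ethyl 4-(2-methylphenyl)butanoate
Conditions: Pd(OAc)2 (2 mol %), SPhos (4 mol %), THF, 50 °C
Reagents that add atoms: none
Why: Negishi sp2–sp3 cross-coupling of an aryl bromide with a primary alkylzinc that tolerates the ester; no stereocentre is formed.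

**Step 2**
Reactants: 3 ethyl 4-(2-methylphenyl)butanoate
Product: 4 5-methyl-3,4-dihydronaphthalen-1(2H)-one
Conditions: CF3SO3H (5 equiv), 1,2-dichloroethane, 80 °C
Reagents that add atoms: none
Why: Intramolecular Friedel–Crafts acylation closes ring B at the only free position ortho to the chain, which places the methyl on C5 of the tetralone.

**Step 3**
Reactants: 4 5-methyl-3,4-dihydronaphthalen-1(2H)-one
Product: 6 rac-5,8a-dimethyl-3,4,6,8a-tetrahydronaphthalen-1(2H)-one, via lithium dienolate 5 (not isolated)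
Conditions: Li (2.2 equiv), NH3(l)/THF, t-BuOH (1.0 equiv), −78 °C; then MeI (5 equiv), −78 °C → rt
Reagents that add atoms: iodomethane, CI
Why: Birch reductive alkylation of an aryl ketone: protonation para to the carbonyl gives the cross-conjugated dienolate, which is C-methylated at the former ipso carbon; this breaks the aromaticity, creates quaternary C10 (racemic) and leaves a 1,4-diene whose tetrasubstituted bond is the later Δ4 olefin.

**Step 4**
Reactants: 6 rac-5,8a-dimethyl-3,4,6,8a-tetrahydronaphthalen-1(2H)-one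
Product: 7 rac-5,8a-dimethyl-3,4,6,7,8,8a-hexahydronaphthalen-1(2H)-one
Conditions: H2 (3 atm), RhCl(PPh3)3 (5 mol %), benzene/EtOH, rt
Reagents that add atoms: none
Why: Homogeneous hydrogenation with RhCl(PPh3)3 saturates the cis-disubstituted olefin and leaves the tetrasubstituted olefin and the ketone untouched.

**Step 5**
Reactants: 7 rac-5,8a-dimethyl-3,4,6,7,8,8a-hexahydronaphthalen-1(2H)-one
Product: 8 (1S,8aS)-5,8a-dimethyl-1,2,3,4,6,7,8,8a-octahydronaphthalen-1-ol
Conditions: ketoreductase (panel hit selective for the (8aS)-ketone), NADP+ (cat.), i-PrOH, phosphate buffer pH 7, 30 °C, stopped near 50% conversion; chromatography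
Reagents that add atoms: none
Why: Enzymatic kinetic resolution by enantiomer-selective ketone reduction, of the kind yeast reductases show with angularly methylated decalones of the Wieland–Miescher type: only (8aS)-7 is reduced (hydride anti to the angular methyl, cis alcohol), so C10 becomes single-handed, and unreacted (8aR)-7 is removed (at most 50% yield).

**Step 6**
Reactants: 8 (1S,8aS)-5,8a-dimethyl-1,2,3,4,6,7,8,8a-octahydronaphthalen-1-ol
Product: 10 (1S,4aR,5R,8aS)-5,8a-dimethyldecahydronaphthalene-1,5-diol, via alkylborane 9 (not isolated)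
Conditions: BH3·SMe2 (4 equiv), THF, 0 → 50 °C; then NaOH, H2O2, 0 → 40 °C
Reagents that add atoms: borane–dimethyl sulfide, [BH3-][S+](C)C (boron in 9); hydrogen peroxide, OO (oxygen on C4)
Why: Hydroboration–oxidation: boron goes to C4, away from the quaternary carbon, and H and B add syn from the α-face opposite the pseudo-axial angular methyl, so C5 gets its α-hydrogen (trans-decalin) and C4 its α-hydroxyl with the methyl β, with retention in the oxidation.

**Step 7**
Reactants: 10 (1S,4aR,5R,8aS)-5,8a-dimethyldecahydronaphthalene-1,5-diol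
Product: 12 (4aR,5R,8aS)-5-hydroxy-5,8a-dimethyl-4a,5,6,7,8,8a-hexahydronaphthalen-1(4H)-one, via hydroxy ketone 11 (not isolated)
Conditions: 2-iodoxybenzoic acid (IBX, 3 equiv), DMSO, 75 °C
Reagents that add atoms: none
Why: IBX oxidises the secondary alcohol and then dehydrogenates the ketone to the enone (Nicolaou dehydrogenation); the only enolisable α-carbon is C8 because C10 is quaternary, and the tertiary alcohol is inert.

**Step 8**
Reactants: 12 (4aR,5R,8aS)-5-hydroxy-5,8a-dimethyl-4a,5,6,7,8,8a-hexahydronaphthalen-1(4H)-one; 13 isopropenylmagnesium bromide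
Product: 14 (3R,4aR,5R,8aS)-5-hydroxy-5,8a-dimethyl-3-(prop-1-en-2-yl)octahydronaphthalen-1(2H)-one
Conditions: 13 (4 equiv), CuBr·SMe2 (0.3 equiv), THF, −78 → −30 °C; aq NH4Cl
Reagents that add atoms: none
Why: Copper-catalysed conjugate addition to the rigid trans-fused enone: axial attack on the α-face (trans to the C5–C4 bond, away from the axial angular methyl) sets C7 with the side chain α, and one equivalent of Grignard is spent on the tertiary hydroxyl.

**Step 9**
Reactants: 14 (3R,4aR,5R,8aS)-5-hydroxy-5,8a-dimethyl-3-(prop-1-en-2-yl)octahydronaphthalen-1(2H)-one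
Product: 15 (1S,3R,4aR,5R,8aS)-5,8a-dimethyl-3-(prop-1-en-2-yl)decahydronaphthalene-1,5-diol
Conditions: Li, NH3(l), THF, EtOH, −78 → −33 °C; NH4Cl
Reagents that add atoms: none
Why: Dissolving-metal ketone reduction gives the thermodynamically preferred equatorial 9β-alcohol (the axial epimer would be 1,3-diaxial to the C7 side chain), which sets C9; the isolated isopropenyl olefin is not reduced.

**Step 10**
Reactants: 15 (1S,3R,4aR,5R,8aS)-5,8a-dimethyl-3-(prop-1-en-2-yl)decahydronaphthalene-1,5-diol; 16 (3R)-3-methylpentanoic acid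
Product: 17 (1S,3R,4aR,5R,8aS)-5-hydroxy-5,8a-dimethyl-3-(prop-1-en-2-yl)decahydronaphthalen-1-yl (3R)-3-methylpentanoate
Conditions: DCC, DMAP, CH2Cl2, rt → 40 °C
Reagents that add atoms: none
Why: Steglich esterification acylates the secondary equatorial alcohol only; the tertiary C4 alcohol does not react, and the acyl stereocentre (β to the carbonyl) is not at risk.

**Step 11**
Reactants: 17 (1S,3R,4aR,5R,8aS)-5-hydroxy-5,8a-dimethyl-3-(prop-1-en-2-yl)decahydronaphthalen-1-yl (3R)-3-methylpentanoate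
Product: 19 (1S,3R,4aR,5R,8aS)-5-hydroxy-5,8a-dimethyl-3-(3-oxoprop-1-en-2-yl)decahydronaphthalen-1-yl (3R)-3-methylpentanoate, via allylic alcohol 18 (not isolated)
Conditions: SeO2 (0.5 equiv), t-BuOOH, CH2Cl2, rt; then MnO2, CH2Cl2, rt
Reagents that add atoms: tert-butyl hydroperoxide, CC(C)(C)OO (oxygen source); selenium dioxide, O=[Se]=O (oxygen carrier)
Why: SeO2 allylic oxidation (ene reaction, then 2,3-sigmatropic shift) attacks the methyl of the 1,1-disubstituted olefin in preference to the ring methine, and MnO2 takes the allylic alcohol on to the enal; no stereocentre is touched.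

**Step 12**
Reactants: 19 (1S,3R,4aR,5R,8aS)-5-hydroxy-5,8a-dimethyl-3-(3-oxoprop-1-en-2-yl)decahydronaphthalen-1-yl (3R)-3-methylpentanoate
Product: 20 2-[(2R,4S,4aS,8R,8aR)-8-hydroxy-4a,8-dimethyl-4-{[(3R)-3-methylpentanoyl]oxy}decahydronaphthalen-2-yl]prop-2-enoic acid
Conditions: NaClO2, NaH2PO4, 2-methyl-2-butene, t-BuOH/H2O, rt
Reagents that add atoms: sodium chlorite, [Na+].[O-]Cl=O
Why: Pinnick oxidation converts the enal to the acrylic acid without touching the ester, the tertiary alcohol or the olefin.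

**Compound list**
1 | 2-bromotoluene | Cc1ccccc1Br | starting material
2 | (4-ethoxy-4-oxobutyl)zinc bromide | CCOC(=O)CCC[Zn]Br | starting material
3 | ethyl 4-(2-methylphenyl)butanoate | CCOC(=O)CCCc1ccccc1C | intermediate
4 | 5-methyl-3,4-dihydronaphthalen-1(2H)-one | Cc1cccc2c1CCCC2=O | intermediate
5 | lithium 5-methyl-2,3,4,6-tetrahydronaphthalen-1-olate | [Li+].[O-]C1=C2C=CCC(C)=C2CCC1 | intermediate
6 | rac-5,8a-dimethyl-3,4,6,8a-tetrahydronaphthalen-1(2H)-one (racemate, C8a unspecified) | CC1=C2CCCC(=O)C2(C)C=CC1 | intermediate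
7 | rac-5,8a-dimethyl-3,4,6,7,8,8a-hexahydronaphthalen-1(2H)-one (racemate, C8a unspecified) | CC1=C2CCCC(=O)C2(C)CCC1 | intermediate
8 | (1S,8aS)-5,8a-dimethyl-1,2,3,4,6,7,8,8a-octahydronaphthalen-1-ol | C1C[C@H](O)[C@@]2(C)CCCC(C)=C2C1 | intermediate
9 | [(1S,4aS,5S,8aS)-1-(boranyloxy)-5,8a-dimethyldecahydronaphthalen-5-yl]borane (BH2 α on C4, H α on C5) | C1C[C@H](OB)[C@@]2(C)CCC[C@@](C)(B)[C@@H]2C1 | intermediate
10 | (1S,4aR,5R,8aS)-5,8a-dimethyldecahydronaphthalene-1,5-diol | C1C[C@H](O)[C@@]2(C)CCC[C@@](C)(O)[C@@H]2C1 | intermediate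
11 | (4aR,5R,8aS)-5-hydroxy-5,8a-dimethyl-3,4,4a,5,6,7,8,8a-octahydronaphthalen-1(2H)-one | C1CC(=O)[C@@]2(C)CCC[C@@](C)(O)[C@@H]2C1 | intermediate
12 | (4aR,5R,8aS)-5-hydroxy-5,8a-dimethyl-4a,5,6,7,8,8a-hexahydronaphthalen-1(4H)-one | C1=CC(=O)[C@@]2(C)CCC[C@@](C)(O)[C@@H]2C1 | intermediate
13 | isopropenylmagnesium bromide | CC(=C)[Mg]Br | starting material
14 | (3R,4aR,5R,8aS)-5-hydroxy-5,8a-dimethyl-3-(prop-1-en-2-yl)octahydronaphthalen-1(2H)-one | CC(=C)[C@H]1CC(=O)[C@@]2(C)CCC[C@@](C)(O)[C@@H]2C1 | intermediate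
15 | (1S,3R,4aR,5R,8aS)-5,8a-dimethyl-3-(prop-1-en-2-yl)decahydronaphthalene-1,5-diol | CC(=C)[C@H]1C[C@H](O)[C@@]2(C)CCC[C@@](C)(O)[C@@H]2C1 | intermediate
16 | (3R)-3-methylpentanoic acid | CC[C@@H](C)CC(=O)O | starting material
17 | (1S,3R,4aR,5R,8aS)-5-hydroxy-5,8a-dimethyl-3-(prop-1-en-2-yl)decahydronaphthalen-1-yl (3R)-3-methylpentanoate | CC(=C)[C@H]1C[C@H](OC(=O)C[C@H](C)CC)[C@@]2(C)CCC[C@@](C)(O)[C@@H]2C1 | intermediate
18 | (1S,3R,4aR,5R,8aS)-5-hydroxy-3-(3-hydroxyprop-1-en-2-yl)-5,8a-dimethyldecahydronaphthalen-1-yl (3R)-3-methylpentanoate | C=C(CO)[C@H]1C[C@H](OC(=O)C[C@H](C)CC)[C@@]2(C)CCC[C@@](C)(O)[C@@H]2C1 | intermediate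
19 | (1S,3R,4aR,5R,8aS)-5-hydroxy-5,8a-dimethyl-3-(3-oxoprop-1-en-2-yl)decahydronaphthalen-1-yl (3R)-3-methylpentanoate | C=C(C=O)[C@H]1C[C@H](OC(=O)C[C@H](C)CC)[C@@]2(C)CCC[C@@](C)(O)[C@@H]2C1 | intermediate
20 | 2-[(2R,4S,4aS,8R,8aR)-8-hydroxy-4a,8-dimethyl-4-{[(3R)-3-methylpentanoyl]oxy}decahydronaphthalen-2-yl]prop-2-enoic acid (CNP0471281.3) | C=C(C(=O)O)[C@H]1C[C@H](OC(=O)C[C@H](C)CC)[C@@]2(C)CCC[C@@](C)(O)[C@@H]2C1 | target

**Step count and risks**
Total steps: 12. Longest linear sequence: 12 (1 → 20).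

Most likely to fail:

Step 3 (reductive methylation). The risks are over-reduction of the carbonyl, O-methylation and proton quench of the dienolate. The fallback separates reduction from alkylation. It sets out from 4: the Birch reduction (Li, NH3, t-BuOH) is freed of ammonia and quenched with Me3SiCl/Et3N to give trimethyl[(5-methyl-2,3,4,6-tetrahydronaphthalen-1-yl)oxy]silane F1, which is distilled. MeLi in THF then regenerates salt-free lithium dienolate 5, and MeI at −78 °C gives 6, where the route is rejoined.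

Step 5 (enzymatic resolution). No panel enzyme may accept the hindered ketone, or the selectivity may be low. The fallback is a classical resolution through diastereomeric esters and sets out from 7. NaBH4 (MeOH, 0 °C; hydride anti to the angular methyl) gives rac-(1S*,8aS*)-5,8a-dimethyl-1,2,3,4,6,7,8,8a-octahydronaphthalen-1-ol F2. Esterification with (2S)-2-methoxy-2-phenylacetic acid (DCC, DMAP) gives (1S,8aS)-5,8a-dimethyl-1,2,3,4,6,7,8,8a-octahydronaphthalen-1-yl (2S)-2-methoxy-2-phenylacetate F3 and its diastereomer (1R,8aR)-5,8a-dimethyl-1,2,3,4,6,7,8,8a-octahydronaphthalen-1-yl (2S)-2-methoxy-2-phenylacetate F4. These are separated by chromatography or crystallisation, and K2CO3/MeOH releases 8 from F3, where the route is rejoined.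

Step 6 (hydroboration of the hindered tetrasubstituted olefin). Conversion may be slow, or the facial or positional selectivity may be poor. The fallback is oxygenation and then hydrogenation, and sets out from 8. The singlet-oxygen ene reaction (O2, hν, tetraphenylporphyrin, CH2Cl2) abstracts H from C6, the carbon geminal to the bulky quaternary side, and delivers oxygen to C4 from the α-face, giving (1S,5R,8aS)-5-hydroperoxy-5,8a-dimethyl-1,2,3,5,6,7,8,8a-octahydronaphthalen-1-ol F5. PPh3 reduces this in the same flask to (1S,5R,8aS)-5,8a-dimethyl-1,2,3,5,6,7,8,8a-octahydronaphthalene-1,5-diol F6. Hydrogenation (H2, PtO2, EtOAc) from the α-face, opposite the angular methyl, installs the C5 α-hydrogen and gives 10, where the route is rejoined.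

**Further compounds**
F1 | step 3 | trimethyl[(5-methyl-2,3,4,6-tetrahydronaphthalen-1-yl)oxy]silane | C[Si](C)(C)OC1=C2C=CCC(C)=C2CCC1
F2 | step 5 | rac-(1S*,8aS*)-5,8a-dimethyl-1,2,3,4,6,7,8,8a-octahydronaphthalen-1-ol (racemate, one enantiomer drawn) | C1C[C@H](O)[C@@]2(C)CCCC(C)=C2C1
F3 | step 5 | (1S,8aS)-5,8a-dimethyl-1,2,3,4,6,7,8,8a-octahydronaphthalen-1-yl (2S)-2-methoxy-2-phenylacetate | C1C[C@H](OC(=O)[C@@H](OC)c3ccccc3)[C@@]2(C)CCCC(C)=C2C1
F4 | step 5 | (1R,8aR)-5,8a-dimethyl-1,2,3,4,6,7,8,8a-octahydronaphthalen-1-yl (2S)-2-methoxy-2-phenylacetate | C1C[C@@H](OC(=O)[C@@H](OC)c3ccccc3)[C@]2(C)CCCC(C)=C2C1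
F5 | step 6 | (1S,5R,8aS)-5-hydroperoxy-5,8a-dimethyl-1,2,3,5,6,7,8,8a-octahydronaphthalen-1-ol | C1C[C@H](O)[C@@]2(C)CCC[C@@](C)(OO)C2=C1
F6 | step 6 | (1S,5R,8aS)-5,8a-dimethyl-1,2,3,5,6,7,8,8a-octahydronaphthalene-1,5-diol | C1C[C@H](O)[C@@]2(C)CCC[C@@](C)(O)C2=C1
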